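Slowness opened the meeting: Thursday's flask gained just 1.00 mM of Q in its last 7.00 min, standing at 28.2 mM from 100 mM of J, the limiting reagent by charge.

| setting | Thursday's | Friday's | Monday's | Saturday's | Sunday's |
|---|---|---|---|---|---|
| J | 100 mM | 50.0 mM | 100 mM | 50.0 mM | 100 mM |
| E | 120 mM | 70.0 mM | 120 mM | 120 mM | 240 mM |
| G | 1.00 mM | 1.00 mM | 1.50 mM | 1.00 mM | 0.500 mM |
| time |  |  |  |  | 37 min |

| run | time / min | [Q] / mM |
|---|---|---|
| Thursday's run | 1.3 | 1.7 |
| Thursday's run | 4.0 | 6.0 |
| Thursday's run | 7.7 | 10.4 |
| Thursday's run | 12 | 15.6 |
| Thursday's run | 17 | 20.2 |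
| Thursday's run | 23 | 24.1 |
| Thursday's run | 30 | 27.2 |
| Thursday's run | 37 | 28.2 |
| Friday's run | 1.3 | 1.7 |
| Friday's run | 4.0 | 3.7 |
| Friday's run | 7.7 | 6.2 |
| Friday's run | 12 | 9.0 |
| Friday's run | 17 | 11.2 |
| Friday's run | 23 | 13.1 |
| Friday's run | 30 | 13.5 |
| Friday's run | 37 | 14.4 |
| Monday's run | 1.3 | 2.7 |
| Monday's run | 4.0 | 8.5 |
| Monday's run | 7.7 | 15.2 |
| Monday's run | 12 | 22.6 |
| Monday's run | 17 | 29.3 |
| Monday's run | 23 | 33.7 |
| Monday's run | 30 | 35.4 |
| Monday's run | 37 | 36.8 |
| Saturday's run | 1.3 | 1.5 |
| Saturday's run | 4.0 | 5.2 |
| Saturday's run | 7.7 | 8.3 |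
| Saturday's run | 12 | 13.4 |
| Saturday's run | 17 | 15.6 |
| Saturday's run | 23 | 17.4 |
| Saturday's run | 30 | 18.9 |
| Saturday's run | 37 | 18.8 |

(standard deviation of a reading: 0.3 mM)

* the power of [E] that the first rate follows, about the charge of the Thursday's run; measure it at two percent of J made into Q
* the power of [G] that the first rate follows, about the charge of the Thursday's run; measure it at two percent of J made into Q
* Q in the Sunday's run at 37 min, as a share of the J charged
* which of these the readings show (the product kills the catalyst / the catalyst wakes slowly / the substrate is lost by itself / the catalyst dies in pairs)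

- Overall: J + E -> Q, with G as catalyst.
- Constant volume, constant temperature.
- What is held in complexes is read along with the free species.
- "The second partner" is E.
- An order is taken over about fifteen percent of the charge, up and down.

The analyst reported no lag: Thursday's flask already showed 1.31 mM min⁻¹ at its first reading, and its pace r, meaning Q over time at 7.7 min, was 1.35 mM min⁻¹.

The kineticist compared Thursday's and Saturday's flasks, which share their E and G. From 17 min to 23 min, Thursday's gained 3.90 mM and Saturday's 1.80 mM, a ratio of 2.17 against 1.25 at 7.7 min, although Thursday's flask held more Q. She argued that a catalyst failing alike in both flasks leaves that ratio unchanged, and that poisoning by Q should lower it. She therefore proposed that J disappears on its own clock.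

To put a number on the clock, the secretary divided Thursday's Q at 37 min by r and called the result the working time τ, 20.9 min. Monday's flask, with more G, gave 18.6 min: as readings, its r stood higher than Thursday's by a factor of 1.46, and its τ lower by a factor of 1.12.

The analyst then took the power of E, a_E, from Friday's and Saturday's paces, 0.541, and the power of G, a_G, from Monday's and Thursday's, 0.936. Sunday's flask charges the same J as Thursday's, so the secretary kept Thursday's τ and scaled r to 1.03 mM min⁻¹. The product r·τ gives 21.4% of the J charged.

The forecast, a separate reckoning, stood higher, with 0.6 for E, 0.95 for G, 24.5% for Sunday and the verdict "the substrate is lost by itself", on the ground that “J must be vanishing by itself, first order”.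

The flask gives 0.47 for E, 1.0 for G, 22.7% for Sunday, and the substrate is lost by itself.

    G + J ⇌ GJ, settled at all times (27.70 M⁻¹)
    GJ + E ⇌ GJE, settled at all times (14.20 M⁻¹)
    GJE → Q + G (2.664 min⁻¹)
    J → Gy (0.07440 min⁻¹)

In Sunday's run, J going to Gy took 11 percentage points from Q at 37 min: the run stands at 22.7% with that reaction and reaches 33.8% without it. Divided by the reckoned pace of 1.03 mM min⁻¹, the Q of Sunday's run gives a working time of 22.1 min, beside Thursday's 20.9 min, and the same run without the reaction gives 32.9 min.

Readings and results come from a simulation with constants of no real substance; the scatter is artificial.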